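Monomer is conserved, so in the south-east run whatever stands neither free nor in chains has gone somewhere else, and that gap is the thing to watch.

| setting | south-east | flask |
|---|---|---|
| free monomer | 2 M | 2.0 M |
| transfer agent | 0.060 M | 0.0600 M |
| initiator | 7.3 mol% | 7.3 mol% |
| remark | the very flask that is asked about, followed so far |  |
| time |  | 3.0 h |

south-east run (percent of the free monomer charged)

| time / min | monomer in chains / % | free monomer / % |
|---|---|---|
| 5.00 | 5.4 | 93.9 |
| 10.0 | 9.3 | 90.7 |
| 15.0 | 9.1 | 88.4 |
| 20.0 | 14.7 | 83.8 |
| 25.0 | 16.3 | 82.2 |
| 30.0 | 16.5 | 79.4 |
| 40.0 | 19.2 | 74.0 |

(each reading ± 1 percentage point)

- the average divides the monomer in chains by the number of chains begun, living and dead together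
- the earlier runs do not show the number of chains; that part of a forecast is a guess

- whether the average number of monomer units in a chain (chains begun, living or dead) reaches 10 by 3.0 h (yes / no)
- average number of monomer units in a chain (chains begun, living or dead) at 3.0 h

What does a length of 10 cost? Count one chain per initiator charged, which is my assumption because the runs show no chains. That gives 0.146 M of chains, so the flask must put its needed share, the wanted length times the initiator loading, into chains: 73.0 % of the free monomer charged.

And if the transfer agent begins chains too? Then the count rises and the needed share with it, so this is the lenient case.

Can the flask pay? By 40.0 min the south-east run has lost 26.0 % of its free monomer, and 19.2 % sits in chains. As a reading, then, 73.8 % of what reacts reaches chains. Put that back in: a charge used up completely gives a length of 10.1, with hardly any margin.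

But is it used up by 3.0 h? Go round again. Taken as steady, the same reading gives a first-order loss of 0.00753 /min, which reckons 74.2 % reacted by then and a length of 7.51. That is my estimate, and a high one if the loss slows, as the scattered readings hint: up to 10.0 min they give a steeper 0.00976 /min. My answer is no.

The forecast differs: yes, with 16, on the grounds “I read 7.3 mol% as relative to transfer agent”, which gave it about 0.07 M of chains.

The flask gives no, with an average of 4.99 at 3.0 h.

    free monomer + initiator → living end + monomer in chains (k = 0.0950 /M/min)
    free monomer + living end → monomer in chains + living end, rate k2*[living end]*[free monomer] (k = 0.0410 /M/min)
    living end + transfer agent → dead chain (kL = 0.0350 /M/min)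
    free monomer → uncatalysed product (k = 0.00150 /min)
    living end → dead end (k = 0.0110 /min)

Initiator stands at 0 % in the flask at that time, and living end, dead chain and dead end add up to 0.146 M, the 0.146 M counted. The flask holds 36.4 % in chains, less than its needed share of 73.0 %. The neighbour charged with 12 mol% of initiator has a needed share of 120 %, and its 52.7 % in chains gives an average of 4.39.

(Readings and results stem from a simulated flask from invented constants; the scatter is artificial.)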